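**Assumption:** the target (5,7,8,3',4',5'-hexamethoxyflavone) is planar and achiral, with no stereocentres, so "single enantiomer" imposes no stereochemical requirement. The route has not been run; the key step is a proposal.

## Retrosynthetic overview

1. Both benzene rings are purchased: acetophenone 1 supplies the A ring plus C3/C4, and ester 2 supplies the B ring plus C2.
2. C2–C3 bond: crossed Claisen condensation of 1 and 2 gives 1,3-diketone 3.
3. O1–C8a bond (the only ring formed, the pyranone C ring): the A ring of 3 is oxidised to an acyl-p-quinone, which the diketone enol oxygen closes onto by 6-endo oxa-Michael addition, giving 5,8-dihydroxyflavone 4 (new step).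
4. Double O-methylation of 4 gives target 5.
5. Ring order: A and B purchased, C ring formed in step 2; no stereocentres to set.

## Route

**Step 1**
Reactants: 1, 2',4',5'-trimethoxyacetophenone; 2, methyl 3,4,5-trimethoxybenzoate
Product: 3, 1-(2,4,5-trimethoxyphenyl)-3-(3,4,5-trimethoxyphenyl)propane-1,3-dione (mainly the chelated enol)
Conditions: NaH (2.5 equiv), THF, 0 °C to reflux, 5 h (1 added slowly to NaH/2); then aq HCl
Reagents that add atoms: none
Why: Crossed Claisen condensation; only 1 is enolisable, 2 cannot self-condense, and the product is removed as its stabilised sodium β-diketonate, which drives the equilibrium.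

**Step 2**
Reactants: 3, 1-(2,4,5-trimethoxyphenyl)-3-(3,4,5-trimethoxyphenyl)propane-1,3-dione
Product: 4, 5,8-dihydroxy-7-methoxy-2-(3,4,5-trimethoxyphenyl)-4H-chromen-4-one
Conditions: CAN (4.4 equiv), MeCN–H2O 3:1, 0.02 M, 0 °C to rt, 1 h; then sat. aq Na2S2O4, rt, 15 min
Reagents that add atoms: water, O (supplies the two new phenolic oxygens at C5 and C8; the original 2'- and 5'-methoxy groups leave as methanol)
Why: Proposed new method: Ce(IV) should oxidise only the A ring, since it alone has a para-dimethoxy pair (estimated about 1.3 V against about 1.7 V vs SCE for the 3,4,5-trimethoxyaroyl B ring), and ipso-hydration with loss of two MeOH gives a 2-acyl-5-methoxy-1,4-benzoquinone; its C3 (the former C6'–H) is then a Michael acceptor activated by both the ring carbonyl and the side-chain carbonyl, the distal enol oxygen adds 6-endo-trig (attack by carbon or by the other oxygen would need a four-membered ring, and the B ring is not electrophilic), and tautomerisation gives hydroquinone 4 (excess Ce(IV) takes it to the flavone-5,8-quinone and dithionite returns 4); the closest known reactions are CAN oxidative demethylation of 2,5-dimethoxyaryl ketones to acylquinones and intramolecular phenol-O Michael closure onto aroylquinones (xanthone-1,4-dione formation), and to my knowledge this has not been shown for enol-O closure of a 1,3-diaryl-1,3-diketone to a flavone.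

**Step 3**
Reactants: 4, 5,8-dihydroxy-7-methoxy-2-(3,4,5-trimethoxyphenyl)-4H-chromen-4-one
Product: 5, 5,7,8-trimethoxy-2-(3,4,5-trimethoxyphenyl)-4H-chromen-4-one (target)
Conditions: MeI (6 equiv), K2CO3 (6 equiv), DMF, N2, 50 °C, 12 h
Reagents that add atoms: iodomethane, CI (two methyl groups)
Why: Williamson O-methylation; the free 8-OH reacts quickly and the carbonyl-chelated 5-OH more slowly, hence excess MeI and mild heating, with N2 to stop the hydroquinone dianion autoxidising.

## Compound list

1 | 2',4',5'-trimethoxyacetophenone | CC(=O)c1cc(OC)c(OC)cc1OC | starting material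
2 | methyl 3,4,5-trimethoxybenzoate | COC(=O)c1cc(OC)c(OC)c(OC)c1 | starting material
3 | 1-(2,4,5-trimethoxyphenyl)-3-(3,4,5-trimethoxyphenyl)propane-1,3-dione | COc1cc(OC)c(C(=O)CC(=O)c2cc(OC)c(OC)c(OC)c2)cc1OC | intermediate
4 | 5,8-dihydroxy-7-methoxy-2-(3,4,5-trimethoxyphenyl)-4H-chromen-4-one | COc1cc(O)c2c(=O)cc(-c3cc(OC)c(OC)c(OC)c3)oc2c1O | intermediate
5 | 5,7,8-trimethoxy-2-(3,4,5-trimethoxyphenyl)-4H-chromen-4-one | COc1cc(-c2cc(=O)c3c(OC)cc(OC)c(OC)c3o2)cc(OC)c1OC | target

## Summary

Total steps: 3. Longest linear sequence: 3.

Steps most likely to fail:

1. **Step 2 (proposed new step).** Risks: Ce(IV) oxidising the diketone enol instead of the arene; sluggish oxidation of the acyl-deactivated ring; hydrolysis of the 7-OMe in the over-oxidised quinone. Fallback (known chemistry, different logic): start with the phenol oxygen already in place. Friedel–Crafts acetylation of 1,2,3,5-tetramethoxybenzene with AcCl/AlCl3, with concomitant cleavage of the hindered ortho-OMe, gives 2'-hydroxy-3',4',6'-trimethoxyacetophenone. O-aroylation with 3,4,5-trimethoxybenzoyl chloride, Baker–Venkataraman rearrangement (KOH/pyridine) and AcOH/H2SO4 cyclodehydration then give 5 directly.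

2. **Step 1.** Risks: self-aldol of 1; low electrophilicity of the electron-rich ester. Fallback: make 3 through an ynone instead of an enolate acylation. Pd/Cu acyl-Sonogashira coupling of 2,4,5-trimethoxybenzoyl chloride with 5-ethynyl-1,2,3-trimethoxybenzene, then Et2NH conjugate addition and aqueous acid hydrolysis of the enaminone, gives 3.

3. **Step 3.** Risks: incomplete methylation of the chelated 5-OH; air oxidation of the hydroquinone dianion back to the quinone. Fallback: do not isolate 4. Omit the dithionite quench in step 2, take the flavone-5,8-quinone forward, and carry out a one-pot reductive methylation (Na2S2O4, Bu4NBr, aq KOH/THF, Me2SO4) so the dianion is generated and trapped under reducing conditions.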